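South-west was the run I had to work from, and I wanted from it how long a flask of this kind keeps to its early curve.

| setting | south-west | epsilon | zeta | gamma | delta |
|---|---|---|---|---|---|
| starting material | 0.58 M | 0.86 M | 0.86 M | 0.86 M | 0.86 M |
| reagent | 0.516 M | 0.516 M | 1.50 M | 0.250 M | 0.516 M |
| precatalyst | 37 mM | 37 mM | 12 mM | 10 mM | 25 mM |
| remark | run made earlier |  |  |  |  |
| time |  | 25 h | 25 h | 25 h | 25 h |

south-west run (percent of the starting material charged)

| time / h | target / % | starting material / % |
|---|---|---|
| 2.00 | 0 | 100.3 |
| 5.00 | 1.6 | 99.4 |
| 10.0 | 3.9 | 95.4 |
| 15.0 | 9.1 | 92.2 |

(standard deviation of a reading: 0.5 percentage points)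

- candidate steps: reagent + free catalyst -> catalyst intermediate A; catalyst intermediate A -> by-product + catalyst intermediate B; starting material + catalyst intermediate B -> catalyst intermediate C; catalyst intermediate C -> free catalyst + target; free catalyst -> spent catalyst A; 2 catalyst intermediate A -> spent catalyst B; precatalyst -> free catalyst
- no earlier run changes the charge of precatalyst; that part of a forecast is a guess

- ranking by amount of target, in percent of the starting material charged, from high to low, at 25 h (epsilon / zeta / gamma / delta)
- the amount of target, in percent of the starting material charged of the flask you put first, at 25 h
- the amount of target, in percent of the starting material charged of the flask you put last, at 25 h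

A bench rule of mine for a curve that starts with a delay is to let target grow with the square of the time. South-west allowed it: from 10.0 h to 15.0 h target rose by a factor of 2.33, and the square of the time ratio is 2.25. So I scaled the last reading of south-west, as a reading with its scatter, by the square of the time.

Epsilon has the same reagent and precatalyst as south-west, so I kept the curve of south-west in molar terms, assuming that more starting material changed nothing:

[target] in epsilon at 25 h = 9.1% of 0.58 M, times the square of 25 h over 15.0 h, over 0.86 M = 17.0% of the starting material charged

The other flasks change the precatalyst, which is a guess, so I put no number on them.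

The rule has a border. Each turn takes one reagent and one starting material, and in epsilon reagent is the limiting reagent, 0.516 M against 0.86 M, so target stops at a ceiling of 60.0%. The curve meets that charge at:

time = 15.0 h times the square root of 0.516 M over 9.1% of 0.58 M = 46.9 h

This run-out time is when the square rule has used the charged reagent. Epsilon is read at half of it, so the rule gave 71.6% of the reagent still in the flask.

The forecast gave epsilon > delta > zeta > gamma, with 20% first and 3% last, on the ground that the curve “fits slow release of active catalyst from the precatalyst”. Its top stood above my figure.

The flasks gave epsilon > delta > zeta > gamma, with epsilon at 18.6% and gamma at 5.04%.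

    reagent + free catalyst → catalyst intermediate A (k = 31.0 M⁻¹ h⁻¹)
    catalyst intermediate A → by-product + catalyst intermediate B (k = 2.40 h⁻¹)
    starting material + catalyst intermediate B → catalyst intermediate C (k = 2.90 M⁻¹ h⁻¹)
    catalyst intermediate C → free catalyst + target (k = 130 h⁻¹)
    free catalyst → spent catalyst A (k = 1.30 × 10⁻⁴ h⁻¹)
    2 catalyst intermediate A → spent catalyst B (k = 2.40 M⁻¹ h⁻¹)
    precatalyst → free catalyst (k = 0.0160 h⁻¹)

Read at 28.9 h instead, epsilon had moved by 5 points. At 25 h epsilon held 66.8% of its reagent against my 71.6%. The same flask as epsilon read at 4.0 d, twice the run-out time of 46.9 h, held 0% of its reagent and target at 59.5%.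

(The data are simulated with constants of no real substance; scatter was added.)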